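**Plan**

Retrosynthesis first cuts the C3–Br bond (bromination of the free indole) and then the N–S bond, leading back to 5,6-dibromo-1-(phenylsulfonyl)indole.
The benzene ring is then opened at C5–C6. C5 and C6 are neighbouring CBr carbons flanked by the CH carbons C4 and C7, which is the pattern left when two bromoalkyne termini on pyrrole C2 and C3 join and the C4/C7 diradical takes up two hydrogens.
Behind that, the two C(sp)–Br bonds, the two pyrrole–alkyne bonds and the C2–I bond are cut, back to 3-bromo-1-(triisopropylsilyl)pyrrole.
Forward, the pyrrole ring is bought and the benzene ring is the only ring made; it closes in step 5, after N-group exchange, C2 iodination, double alkynylation and alkyne bromination.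
The target is achiral; no stereocentre arises at any stage.

Key step: step 5

Remark: 3-bromo-1H-pyrrole 2 and the bis(bromoalkyne) 9 are assumed too labile to store, so each is taken on at once in solution and 9 is never concentrated to dryness.

**Route**

Step 1
Reactants: 1 3-bromo-1-(triisopropylsilyl)-1H-pyrrole
Product: 3 3-bromo-1-(phenylsulfonyl)-1H-pyrrole, via 3-bromo-1H-pyrrole 2 (not isolated)
Conditions: TBAF (1.0 M in THF), THF, 0 °C; aqueous wash, dried solution; then NaH, PhSO2Cl, THF, 0 °C to rt
Reagents that add atoms: benzenesulfonyl chloride, O=S(=O)(Cl)c1ccccc1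
Why: Fluoride cleaves the N–Si bond (desilylation) and the sodium salt of the labile pyrrole is N-sulfonylated at once (sulfonamide formation), which installs an electron-withdrawing group that acidifies C2–H for step 2 and steadies the pyrrole for the hot ring closure.

Step 2
Reactants: 3 3-bromo-1-(phenylsulfonyl)-1H-pyrrole
Product: 5 3-bromo-2-iodo-1-(phenylsulfonyl)-1H-pyrrole, via 2-lithiopyrrole 4 (not isolated)
Conditions: LiN(iPr)2 (LDA), THF, −78 °C; then I2, THF, −78 °C to rt
Reagents that add atoms: iodine, II
Why: In this directed ortho-metalation the C2–H between the sulfonylated nitrogen and the bromine is the most acidic and is removed kinetically at −78 °C, and a prompt quench with the fast electrophile iodine should trap the 2-lithio species before it equilibrates to the 5-lithio isomer or starts a halogen dance.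

Step 3
Reactants: 5 3-bromo-2-iodo-1-(phenylsulfonyl)-1H-pyrrole; 6 trimethylsilylacetylene
Product: 8 1-(phenylsulfonyl)-2,3-bis((trimethylsilyl)ethynyl)-1H-pyrrole, via monoalkyne 7 (not isolated)
Conditions: PdCl2(PPh3)2 (cat.), CuI (cat.), Et3N, DMF, excess 6, sealed tube, rt then 80 °C
Reagents that add atoms: trimethylsilylacetylene (6), C#C[Si](C)(C)C
Why: In this twofold Sonogashira coupling the C2–I bond should add to zerovalent palladium at room temperature and the C3–Br bond of the electron-poor N-sulfonylpyrrole on heating, so one operation attaches both alkynes.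

Step 4
Reactants: 8 1-(phenylsulfonyl)-2,3-bis((trimethylsilyl)ethynyl)-1H-pyrrole
Product: 9 2,3-bis(bromoethynyl)-1-(phenylsulfonyl)-1H-pyrrole
Conditions: N-bromosuccinimide, AgNO3 (cat.), acetone, rt, dark; aqueous work-up, kept cold and in solution
Reagents that add atoms: N-bromosuccinimide, O=C1CCC(=O)N1Br
Why: In this silver-catalysed bromodesilylation AgNO3 activates each silylalkyne for replacement of silicon by bromine from N-bromosuccinimide, a standard direct conversion of trimethylsilylalkynes into 1-bromoalkynes that should leave the deactivated N-sulfonylpyrrole ring untouched.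

Step 5
Reactants: 9 2,3-bis(bromoethynyl)-1-(phenylsulfonyl)-1H-pyrrole; 10 1,4-cyclohexadiene
Product: 12 5,6-dibromo-1-(phenylsulfonyl)-1H-indole, via 4,7-didehydroindole diradical 11 (not isolated)
Conditions: 1,4-cyclohexadiene (50 equiv), chlorobenzene (0.01 M), degassed, sealed tube, 180–200 °C
Reagents that add atoms: none
Why: Heating brings the in-plane π orbitals of the two bromoalkyne termini of the (Z)-hex-3-ene-1,5-diyne unit (pyrrole C2=C3 as the ene part) into bonding overlap, the C5–C6 σ bond forms and the para-benzyne-type diradical 11 results, each radical centre of which abstracts a hydrogen atom from 1,4-cyclohexadiene, which ends as benzene. The closest known reaction is the Bergman cycloaromatization of benzo-fused and five-membered-heteroarene-fused enediynes, including 1,2-bis(bromoethynyl)arenes, which give 2,3-dibromoarenes. The six-membered ring closes by the C1–C6 mode of the enediyne, that is by bond formation between the two alkyne termini, which both become ring sp2 carbons, whereas the competing C1–C5 mode would give a non-aromatic fulvene diradical and is known only for bulky terminal groups. No stereocentre is formed. The step needs unimolecular closure to win over intermolecular radical addition to, or bromine abstraction from, the bromoalkynes, which high dilution, a large excess of the hydrogen donor and exclusion of oxygen should secure, while the placement of Br at C5 and C6 and of H at C4 and C7 is fixed by the connectivity of 9. The electron-withdrawing phenylsulfonyl group should keep the pyrrole ring from oxidation and polymerisation at this temperature.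

Step 6
Reactants: 12 5,6-dibromo-1-(phenylsulfonyl)-1H-indole
Product: 13 5,6-dibromo-1H-indole
Conditions: NaOH (2 M aq.), MeOH/THF, 60 °C
Reagents that add atoms: none
Why: In this base-mediated N-desulfonylation hydroxide attacks sulfur and expels the indolide, which the two bromines make a better leaving group, while the aryl bromides are inert to these conditions.

Step 7
Reactants: 13 5,6-dibromo-1H-indole
Product: 14 3,5,6-tribromo-1H-indole
Conditions: N-bromosuccinimide (1.0 equiv), DMF, 0 °C, dark
Reagents that add atoms: N-bromosuccinimide, O=C1CCC(=O)N1Br
Why: In this electrophilic aromatic substitution C3 is by far the most nucleophilic position of an N–H indole, so one equivalent of N-bromosuccinimide should brominate it selectively while the benzene ring, deactivated by two bromines, stays unchanged.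

**Compound list**

1 | 3-bromo-1-(triisopropylsilyl)-1H-pyrrole | CC(C)[Si](C(C)C)(C(C)C)n1ccc(Br)c1 | starting material
2 | 3-bromo-1H-pyrrole | Brc1cc[nH]c1 | intermediate (not isolated)
3 | 3-bromo-1-(phenylsulfonyl)-1H-pyrrole | Brc1ccn(S(=O)(=O)c2ccccc2)c1 | intermediate
4 | (3-bromo-1-(phenylsulfonyl)-1H-pyrrol-2-yl)lithium | [Li]c1c(Br)ccn1S(=O)(=O)c1ccccc1 | intermediate (not isolated)
5 | 3-bromo-2-iodo-1-(phenylsulfonyl)-1H-pyrrole | Brc1ccn(S(=O)(=O)c2ccccc2)c1I | intermediate
6 | trimethylsilylacetylene | C#C[Si](C)(C)C | starting material
7 | 3-bromo-1-(phenylsulfonyl)-2-((trimethylsilyl)ethynyl)-1H-pyrrole | C[Si](C)(C)C#Cc1c(Br)ccn1S(=O)(=O)c1ccccc1 | intermediate (not isolated)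
8 | 1-(phenylsulfonyl)-2,3-bis((trimethylsilyl)ethynyl)-1H-pyrrole | C[Si](C)(C)C#Cc1ccn(S(=O)(=O)c2ccccc2)c1C#C[Si](C)(C)C | intermediate
9 | 2,3-bis(bromoethynyl)-1-(phenylsulfonyl)-1H-pyrrole | BrC#Cc1ccn(S(=O)(=O)c2ccccc2)c1C#CBr | intermediate
10 | 1,4-cyclohexadiene | C1=CCC=CC1 | starting material
11 | 5,6-dibromo-1-(phenylsulfonyl)-1H-indole-4,7-diyl diradical | Brc1[c]c2ccn(S(=O)(=O)c3ccccc3)c2[c]c1Br | intermediate (not isolated)
12 | 5,6-dibromo-1-(phenylsulfonyl)-1H-indole | Brc1cc2ccn(S(=O)(=O)c3ccccc3)c2cc1Br | intermediate
13 | 5,6-dibromo-1H-indole | Brc1cc2cc[nH]c2cc1Br | intermediate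
14 | 3,5,6-tribromo-1H-indole | Brc1cc2[nH]cc(Br)c2cc1Br | target

**Count and risks**

Total step count: 7. Longest linear sequence: 7 steps (1 to 14); the route is fully linear.

Step 5 (greatest risk). The wide separation of the alkyne termini on a five-membered ring may slow the closure. Chain addition of cyclohexadienyl radicals to the bromoalkynes, bromine-atom transfer and oligomerisation could then outrun cyclization, or the product could be partly hydrodebrominated at the temperature needed. The fallback no longer builds the benzene ring but buys it and introduces bromine by electrophilic substitution. It leaves the alkyne line altogether, so it sets out from none of the numbered compounds and comes back to the route at 13. Commercial methyl 1H-indole-3-carboxylate F1 would be dibrominated with Br2 in acetic acid, where the C3 ester shields the pyrrole ring and steers both bromines to C5 and C6, to give methyl 5,6-dibromo-1H-indole-3-carboxylate F2. Saponification (NaOH, aqueous MeOH, reflux) should give 5,6-dibromo-1H-indole-3-carboxylic acid F3, which should lose CO2 on heating in acid to give 13, ready for step 7.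

Step 3. Oxidative addition into the C3–Br bond next to the newly installed silylalkyne may be slow, so the reaction could stall after the first coupling while copper-mediated Glaser dimerisation of the alkyne and slow amine-induced loss of the sulfonyl group take over. The fallback sets out from 7, isolated by stopping the coupling at room temperature with one equivalent of 6, and comes back at 9. It makes the C3 alkyne by carbonyl homologation instead of cross-coupling. Bromine–lithium exchange (tert-butyllithium, THF, −100 °C) should give the 3-lithiopyrrole F4, which is trapped with DMF to give 1-(phenylsulfonyl)-2-((trimethylsilyl)ethynyl)-1H-pyrrole-3-carbaldehyde F5. Ramirez olefination (CBr4, PPh3, CH2Cl2, 0 °C) should give 3-(2,2-dibromovinyl)-1-(phenylsulfonyl)-2-((trimethylsilyl)ethynyl)-1H-pyrrole F6. Dehydrobromination with DBU in DMSO at rt should give 3-(bromoethynyl)-1-(phenylsulfonyl)-2-((trimethylsilyl)ethynyl)-1H-pyrrole F7. The conditions of step 4 then convert the remaining silylalkyne into 9.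

Step 4. The exchange may halt after one alkyne, and long contact with the silver salt could promote hydration or oligomerisation of the electron-poor diyne, or bromination of the pyrrole at C5. The fallback sets out from 8 and comes back at 9. It separates silicon removal from bromination. Buffered protodesilylation (TBAF, AcOH, THF, 0 °C) should give 2,3-diethynyl-1-(phenylsulfonyl)-1H-pyrrole F8. Its two terminal C–H bonds would then be brominated without silver by base-mediated reaction with N-bromosuccinimide (DBU, MeCN, 0 °C) to give 9.

**Further compounds**

F1 | step 5 | methyl 1H-indole-3-carboxylate | COC(=O)c1c[nH]c2ccccc12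
F2 | step 5 | methyl 5,6-dibromo-1H-indole-3-carboxylate | COC(=O)c1c[nH]c2cc(Br)c(Br)cc12
F3 | step 5 | 5,6-dibromo-1H-indole-3-carboxylic acid | OC(=O)c1c[nH]c2cc(Br)c(Br)cc12
F4 | step 3 | (1-(phenylsulfonyl)-2-((trimethylsilyl)ethynyl)-1H-pyrrol-3-yl)lithium | [Li]c1ccn(S(=O)(=O)c2ccccc2)c1C#C[Si](C)(C)C
F5 | step 3 | 1-(phenylsulfonyl)-2-((trimethylsilyl)ethynyl)-1H-pyrrole-3-carbaldehyde | O=Cc1ccn(S(=O)(=O)c2ccccc2)c1C#C[Si](C)(C)C
F6 | step 3 | 3-(2,2-dibromovinyl)-1-(phenylsulfonyl)-2-((trimethylsilyl)ethynyl)-1H-pyrrole | BrC(Br)=Cc1ccn(S(=O)(=O)c2ccccc2)c1C#C[Si](C)(C)C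
F7 | step 3 | 3-(bromoethynyl)-1-(phenylsulfonyl)-2-((trimethylsilyl)ethynyl)-1H-pyrrole | BrC#Cc1ccn(S(=O)(=O)c2ccccc2)c1C#C[Si](C)(C)C
F8 | step 4 | 2,3-diethynyl-1-(phenylsulfonyl)-1H-pyrrole | C#Cc1ccn(S(=O)(=O)c2ccccc2)c1C#C
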